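**Retrosynthetic overview**
- The route rests on the quaternary C2 of the dihydropyranone ring (ring B: O1, C2, C3, C4, C4a, C8a). C2 with its oxygen, its methyl, the C3 carbon and the six-carbon side chain is the carbinol carbon of (S)-linalool (OH becomes O1, vinyl becomes C3–C4, homoprenyl becomes the side chain).
- The target is traced back to a MOM-protected (S)-7-bromochroman by three functional-group changes: phenol deprotection, C4 benzylic oxidation and Markovnikov hydration of the side-chain alkene.
- Ring B is the only ring formed; it is closed at O1–C8a by copper-catalysed O-arylation of the tertiary alcohol with the ortho bromide of a dibromoarene. Ring A (the benzene ring) is bought.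
- The cyclisation precursor is cut at C4–C4a: B-alkyl Suzuki coupling of the 9-BBN adduct of (S)-linalool with an aryl iodide.
- The aryl iodide comes from 3-iodophenol by dibromination and MOM protection.

Key step: step 4

Assumption: commercial (S)-(+)-linalool is taken in high enantiomeric purity, because the C–O bond at its carbinol carbon stays intact from step 3 to the target and no later step can raise the enantiomeric purity.

**Step 1**
Reactants: 1 3-iodophenol
Product: 2 2,4-dibromo-5-iodophenol
Conditions: NBS (2.05 equiv), MeCN, 0 °C → rt
Reagents that add atoms: N-bromosuccinimide, O=C1CCC(=O)N1Br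
Why: Electrophilic aromatic bromination, in which the hydroxyl group directs bromine to its para position and to its unhindered ortho position (both also ortho or para to iodine), while the ortho site between OH and I is the most hindered, so both possible monobromides converge on the 2,4-dibromo-5-iodo pattern.

**Step 2**
Reactants: 2 2,4-dibromo-5-iodophenol
Product: 3 1,5-dibromo-2-iodo-4-(methoxymethoxy)benzene
Conditions: MOMCl, i-Pr2NEt, CH2Cl2, 0 °C → rt
Reagents that add atoms: chloromethyl methyl ether, COCCl
Why: Williamson-type O-alkylation of the acidic ortho-bromophenol with the reactive α-chloro ether should give the base-stable MOM acetal needed for the coupling and cyclisation steps.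

**Step 3**
Reactants: 4 (S)-linalool; 5 9-borabicyclo[3.3.1]nonane (9-BBN); 3 1,5-dibromo-2-iodo-4-(methoxymethoxy)benzene
Product: 7 (3S)-1-[2,4-dibromo-5-(methoxymethoxy)phenyl]-3,7-dimethyloct-6-en-3-ol, via B-alkyl-9-BBN adduct 6 (not isolated)
Conditions: 4 (1.0 equiv), 9-BBN (1.3 equiv), THF, 0 °C → rt; then aq. K3PO4 (3 M), 3 (1.05 equiv), Pd(dppf)Cl2·CH2Cl2 (5 mol %), DMF/THF, rt → 50 °C
Reagents that add atoms: none
Why: Anti-Markovnikov hydroboration of the monosubstituted vinyl group by bulky 9-BBN (the trisubstituted alkene and the slowly reacting tertiary hydroxyl are left alone) is followed by B-alkyl Suzuki–Miyaura coupling, in which zerovalent palladium adds to the C–I bond far faster than to either C–Br bond, and the carbinol stereocentre takes no part.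

**Step 4**
Reactants: 7 (3S)-1-[2,4-dibromo-5-(methoxymethoxy)phenyl]-3,7-dimethyloct-6-en-3-ol
Product: 8 (2S)-7-bromo-6-(methoxymethoxy)-2-methyl-2-(4-methylpent-3-en-1-yl)chromane
Conditions: CuI (10 mol %), 3,4,7,8-tetramethyl-1,10-phenanthroline (20 mol %), Cs2CO3 (2 equiv), toluene (0.05 M), 110 °C
Reagents that add atoms: none
Why: Cs2CO3 turns the tertiary alcohol into its alkoxide, which binds the phenanthroline-ligated CuI centre; this monovalent copper alkoxide adds oxidatively into the neighbouring C8a–Br bond to give a trivalent copper aryl alkoxide, and C–O reductive elimination forms O1–C8a and returns monovalent copper. The closest known reaction type is the Ullmann-type copper-catalysed intramolecular O-arylation of alcohols with ortho-haloarenes, which is established for tertiary alcohols giving 2,2-disubstituted chromans. Ring B closes in a 6-exo mode, the oxygen attacking aryl carbon C8a while the C–Br bond that breaks lies outside the new ring. No stereocentre is created, and because the C2–O bond of the linalool-derived carbinol is never broken its S configuration is carried over unchanged. The step needs site selectivity between the two aryl bromides, and the tether secures it: copper is brought to the arene by the alkoxide, and only the bromide ortho to the two-carbon chain can be reached through a six-membered transition structure, so the bromide next to the OMOM group is kept for the target. A C4 methylene in place of a C4 carbonyl also rules out retro-aldol cleavage of the alkoxide under the basic conditions.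

**Step 5**
Reactants: 8 (2S)-7-bromo-6-(methoxymethoxy)-2-methyl-2-(4-methylpent-3-en-1-yl)chromane
Product: 9 5-[(2S)-7-bromo-6-(methoxymethoxy)-2-methylchroman-2-yl]-2-methylpentan-2-ol
Conditions: Co(acac)2 (20 mol %), PhSiH3 (2 equiv), O2 (1 atm), i-PrOH/THF, rt
Reagents that add atoms: dioxygen, O=O
Why: Mukaiyama hydration, in which a cobalt hydride transfers a hydrogen atom to the trisubstituted alkene with Markovnikov selectivity and the tertiary radical is trapped by O2 and reduced by the silane to the tertiary alcohol, under conditions that leave the aryl bromide, the MOM acetal and the aryl ether untouched.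

**Step 6**
Reactants: 9 5-[(2S)-7-bromo-6-(methoxymethoxy)-2-methylchroman-2-yl]-2-methylpentan-2-ol
Product: 10 (2S)-7-bromo-2-(4-hydroxy-4-methylpentyl)-6-(methoxymethoxy)-2-methylchroman-4-one
Conditions: Rh2(cap)4 (dirhodium tetracaprolactamate, 1 mol %), t-BuOOH (70% aq., 5 equiv), NaHCO3 (0.5 equiv), ClCH2CH2Cl, 40 °C
Reagents that add atoms: tert-butyl hydroperoxide, CC(C)(C)OO
Why: Benzylic C–H oxidation, in which tert-butylperoxyl radicals abstract hydrogen from C4 (the only benzylic position, activated by the ortho ring oxygen O1) and the mixed peroxide collapses to the aryl ketone, while the tertiary alcohol and the quaternary C2 carry no oxidisable C–H bond.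

**Step 7**
Reactants: 10 (2S)-7-bromo-2-(4-hydroxy-4-methylpentyl)-6-(methoxymethoxy)-2-methylchroman-4-one
Product: 11 (2S)-7-bromo-6-hydroxy-2-(4-hydroxy-4-methylpentyl)-2-methylchroman-4-one (target)
Conditions: p-TsOH·H2O (0.3 equiv), MeOH, 40 °C
Reagents that add atoms: none
Why: Acid-catalysed transacetalisation of the phenolic MOM ether to methanol is fast for aryl MOM ethers under conditions too mild to ionise the tertiary alcohol or to open the 2,2-disubstituted chromanone.

**Compound list**
1 | 3-iodophenol | Oc1cccc(I)c1 | starting material
2 | 2,4-dibromo-5-iodophenol | Oc1cc(I)c(Br)cc1Br | intermediate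
3 | 1,5-dibromo-2-iodo-4-(methoxymethoxy)benzene | COCOc1cc(I)c(Br)cc1Br | intermediate
4 | (S)-linalool, (3S)-3,7-dimethylocta-1,6-dien-3-ol | CC(C)=CCC[C@@](O)(C)C=C | starting material
5 | 9-borabicyclo[3.3.1]nonane (9-BBN) | B1C2CCCC1CCC2 | starting material
6 | (3R)-1-(9-borabicyclo[3.3.1]nonan-9-yl)-3,7-dimethyloct-6-en-3-ol (B-alkyl-9-BBN adduct; same spatial arrangement as 4, the descriptor changes only through CIP priorities) | CC(C)=CCC[C@@](O)(C)CCB1C2CCCC1CCC2 | intermediate (not isolated)
7 | (3S)-1-[2,4-dibromo-5-(methoxymethoxy)phenyl]-3,7-dimethyloct-6-en-3-ol | CC(C)=CCC[C@@](O)(C)CCc1cc(OCOC)c(Br)cc1Br | intermediate (key-step precursor)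
8 | (2S)-7-bromo-6-(methoxymethoxy)-2-methyl-2-(4-methylpent-3-en-1-yl)chromane | CC(C)=CCC[C@@]1(C)CCc2cc(OCOC)c(Br)cc2O1 | intermediate (key-step product)
9 | 5-[(2S)-7-bromo-6-(methoxymethoxy)-2-methylchroman-2-yl]-2-methylpentan-2-ol | CC(C)(O)CCC[C@@]1(C)CCc2cc(OCOC)c(Br)cc2O1 | intermediate
10 | (2S)-7-bromo-2-(4-hydroxy-4-methylpentyl)-6-(methoxymethoxy)-2-methylchroman-4-one | CC(C)(O)CCC[C@@]1(C)CC(=O)c2cc(OCOC)c(Br)cc2O1 | intermediate
11 | (2S)-7-bromo-6-hydroxy-2-(4-hydroxy-4-methylpentyl)-2-methylchroman-4-one | CC(C)(O)CCC[C@@]1(C)CC(=O)c2cc(O)c(Br)cc2O1 | target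

**Step count**
Total: 7 steps. Longest linear sequence: 7 steps (from 3-iodophenol; 5 steps from (S)-linalool).

**Steps most likely to fail**

1. Step 4 (key ring closure). C–O reductive elimination from the hindered tertiary alkoxide at an electron-rich aryl bromide (para to OMOM) may be slow, so that hydrodebromination or intermolecular reaction at the second bromide takes over. The fallback removes the second bromide from the cyclisation substrate and installs it afterwards. It sets out from 1 and 4 and comes back at 8. Para-selective monobromination of 1 with n-Bu4NBr3 should give 4-bromo-3-iodophenol F1, which is protected with MOMCl and i-Pr2NEt as 1-bromo-2-iodo-4-(methoxymethoxy)benzene F2. B-alkyl Suzuki coupling of F2 with borane 6 (made from 4 and 5 as in step 3) should give (3S)-1-[2-bromo-5-(methoxymethoxy)phenyl]-3,7-dimethyloct-6-en-3-ol F3. With only one C–Br bond present, F3 can be closed under forcing conditions or by zerovalent-palladium catalysis (Pd(OAc)2, 2-(di-tert-butylphosphino)-1,1'-binaphthyl, Cs2CO3, toluene, 80 °C) to (2S)-6-(methoxymethoxy)-2-methyl-2-(4-methylpent-3-en-1-yl)chromane F4. MOM-directed ortho-lithiation of F4 (s-BuLi, TMEDA, THF, −78 °C) at the less hindered ortho position C7, then quenching with BrCCl2CCl2Br, should give 8.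

2. Step 6 (benzylic oxidation). Hydrogen abstraction may be unselective (attack at the OCH2O of the MOM group or degradation of the electron-rich ring), or the reaction may stall at the peroxide or alcohol stage. The fallback brings in the C4 oxygen by alkene hydration instead of C–H oxidation. It sets out from 9 and comes back at 10. Dehydrogenation of 9 with DDQ in dioxane at 90 °C should give 5-[(2S)-7-bromo-6-(methoxymethoxy)-2-methyl-2H-chromen-2-yl]-2-methylpentan-2-ol F5. Mukaiyama hydration of its styrene-type C3=C4 bond (Co(acac)2, PhSiH3, O2) places oxygen at the benzylic carbon and should give (2S)-7-bromo-2-(4-hydroxy-4-methylpentyl)-6-(methoxymethoxy)-2-methylchroman-4-ol F6 as a mixture of C4 epimers. Oxidation of the benzylic alcohol with MnO2 in CH2Cl2 removes the C4 stereocentre and should give 10.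

3. Step 3 (hydroboration and B-alkyl Suzuki coupling). The free tertiary hydroxyl may consume 9-BBN and slow transmetalation, and once the iodide is used up coupling or reduction at a C–Br bond may set in. The fallback forms the same C4–C4a bond by a Heck reaction. It sets out from 3 and 4 and comes back at 7. Ligand-free Heck coupling of 3 with the vinyl group of 4 (Pd(OAc)2, n-Bu4NCl, NaHCO3, DMF, 50 °C) is selective for C–I and should give (1E,3S)-1-[2,4-dibromo-5-(methoxymethoxy)phenyl]-3,7-dimethylocta-1,6-dien-3-ol F7; the quaternary carbinol carbon allows β-hydride elimination only towards the arene. Diimide reduction (2-nitrobenzenesulfonylhydrazide, Et3N, CH2Cl2, rt) should saturate the disubstituted styrenyl alkene faster than the trisubstituted one, without touching the aryl bromides, and give 7.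

**Further compounds**
F1 | step 4 | 4-bromo-3-iodophenol | Oc1ccc(Br)c(I)c1
F2 | step 4 | 1-bromo-2-iodo-4-(methoxymethoxy)benzene | COCOc1ccc(Br)c(I)c1
F3 | step 4 | (3S)-1-[2-bromo-5-(methoxymethoxy)phenyl]-3,7-dimethyloct-6-en-3-ol | CC(C)=CCC[C@@](O)(C)CCc1cc(OCOC)ccc1Br
F4 | step 4 | (2S)-6-(methoxymethoxy)-2-methyl-2-(4-methylpent-3-en-1-yl)chromane | CC(C)=CCC[C@@]1(C)CCc2cc(OCOC)ccc2O1
F5 | step 6 | 5-[(2S)-7-bromo-6-(methoxymethoxy)-2-methyl-2H-chromen-2-yl]-2-methylpentan-2-ol | CC(C)(O)CCC[C@@]1(C)C=Cc2cc(OCOC)c(Br)cc2O1
F6 | step 6 | (2S)-7-bromo-2-(4-hydroxy-4-methylpentyl)-6-(methoxymethoxy)-2-methylchroman-4-ol (C4 epimers) | CC(C)(O)CCC[C@@]1(C)CC(O)c2cc(OCOC)c(Br)cc2O1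
F7 | step 3 | (1E,3S)-1-[2,4-dibromo-5-(methoxymethoxy)phenyl]-3,7-dimethylocta-1,6-dien-3-ol | CC(C)=CCC[C@@](O)(C)/C=C/c1cc(OCOC)c(Br)cc1Br
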